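Everything rests on reading the oxepine ring (O, C2′, C1′, C2, C3, C9, C10) as the furan ring of a benzofuran whose C=C bond has been split by two inserted carbons: C3, which is also a pyranone atom, and C9. A 3-aryloxybenzofuran whose aryl ring carries an ortho propioloyl group is therefore irradiated with a triplet sensitiser: alkyne and furan double bond join in a [2+2] cycloaddition (new bonds C2–C3 and C9–C10) and the strained cyclobutene opens, which closes pyranone and oxepine in one operation. The precursor already holds the hydroxyisopropyl group on the furan and an inert fluorine as placeholder for 5-OH; C10 is set afterwards by enol-ether hydrogenation.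

Key step: step 6

Remark: the tetracycle is called "oxepinochromone" here and numbered as a chromone (O1, C2–C8a), with C9 the oxepine carbon on C3, C10 the oxepine carbon bonded to the ring oxygen that sits on C2′, and B ring C1′–C6′ (C1′ on C2); 9, 10 and 12 are racemic and their stereocentres are erased again in steps 5 and 6.

Step 1
Reactants: 1 methyl 2,4-dihydroxybenzoate
Product: 2 methyl 2-hydroxy-4-(methoxymethoxy)benzoate
Conditions: MOMCl (1.1 equiv), i-Pr2NEt, CH2Cl2, 0 °C → rt
Reagents that add atoms: chloromethyl methyl ether, COCCl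
Why: O-alkylation (acetal formation) that should be selective for the 4-hydroxyl because the 2-hydroxyl is tied up in a hydrogen bond to the ester carbonyl and is far less nucleophilic.

Step 2
Reactants: 2 methyl 2-hydroxy-4-(methoxymethoxy)benzoate; 3 methyl bromoacetate
Product: 5 methyl 3-hydroxy-6-(methoxymethoxy)-1-benzofuran-2-carboxylate, via aryloxyacetate diester 4 (not isolated)
Conditions: K2CO3, DMF, 50 °C; then NaOMe, MeOH, 0 °C → rt; AcOH
Reagents that add atoms: none
Why: Williamson etherification of the remaining phenol, followed in the same flask by Dieckmann condensation of the aryloxyacetate α-carbon onto the benzoate ester, should give the enolised 3-hydroxybenzofuran-2-carboxylate, the MOM ether being stable to base.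

Step 3
Reactants: 5 methyl 3-hydroxy-6-(methoxymethoxy)-1-benzofuran-2-carboxylate; 6 2,6-difluoro-4-methoxybenzaldehyde
Product: 7 methyl 3-(3-fluoro-2-formyl-5-methoxyphenoxy)-6-(methoxymethoxy)-1-benzofuran-2-carboxylate
Conditions: K2CO3, DMF, 60 °C
Reagents that add atoms: none
Why: Nucleophilic aromatic substitution (SNAr) in which the formyl group activates both equivalent ortho fluorines, the hard enolate oxygen is arylated in preference to the fully substituted C2, and the product is deactivated towards a second substitution.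

Step 4
Reactants: 7 methyl 3-(3-fluoro-2-formyl-5-methoxyphenoxy)-6-(methoxymethoxy)-1-benzofuran-2-carboxylate; 8 ethynylmagnesium bromide
Product: 10 racemic 1-(2-fluoro-6-{[2-(2-hydroxypropan-2-yl)-6-(methoxymethoxy)-1-benzofuran-3-yl]oxy}-4-methoxyphenyl)prop-2-yn-1-ol, via bromomagnesium alkoxide of the propargylic alcohol ester 9 (not isolated)
Conditions: 8 (1.1 equiv), THF, −78 → −20 °C; then MeMgBr (5 equiv), −20 °C → rt; aq. NH4Cl
Reagents that add atoms: methylmagnesium bromide, C[Mg]Br
Why: Chemoselective Grignard 1,2-addition, in which the ethynyl reagent takes the aldehyde at low temperature while the conjugated heteroaryl ester is left, after which excess methylmagnesium bromide adds twice to that ester to give the tertiary alcohol, the secondary alkoxide and the acetylide being bystanders.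

Step 5
Reactants: 10 racemic 1-(2-fluoro-6-{[2-(2-hydroxypropan-2-yl)-6-(methoxymethoxy)-1-benzofuran-3-yl]oxy}-4-methoxyphenyl)prop-2-yn-1-ol
Product: 11 1-(2-fluoro-6-{[2-(2-hydroxypropan-2-yl)-6-(methoxymethoxy)-1-benzofuran-3-yl]oxy}-4-methoxyphenyl)prop-2-yn-1-one
Conditions: MnO2 (activated, excess), CH2Cl2, rt
Reagents that add atoms: none
Why: Manganese dioxide oxidation should touch only the doubly activated (benzylic and propargylic) secondary alcohol under neutral conditions, which spares the acid-sensitive tertiary furyl carbinol, the MOM ether and the terminal alkyne.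

Step 6
Reactants: 11 1-(2-fluoro-6-{[2-(2-hydroxypropan-2-yl)-6-(methoxymethoxy)-1-benzofuran-3-yl]oxy}-4-methoxyphenyl)prop-2-yn-1-one
Product: 13 5-fluoro-10-(2-hydroxypropan-2-yl)-7-methoxy-4′-(methoxymethoxy)oxepinochromone (C9=C10 enol ether), via cis-fused cyclobutene photoadduct 12 (not isolated)
Conditions: thioxanthone (10 mol%), hν 405 nm, degassed MeCN (5 mM), 20 °C; then 50 °C in the dark
Reagents that add atoms: none
Why: Proposed new method: triplet energy transfer from thioxanthone to the aryl ynone should give a diradical whose α-carbon, held by the four-atom O–C(aryl)–C(aryl)–C(=O) tether, bonds to furan C3 while the β-carbon bonds to furan C2, an intramolecular [2+2] that creates target bonds C2–C3 and C9–C10 in cyclobutene 12; in 12 the former furan carbons carry oxygen and aryl donors and the C3=C9 alkene is conjugated with the C4 carbonyl, so the σ bond between them (C2–C10) should break in a polar sense (oxocarbenium character at C2, dienolate over C10, C9, C3 and the C4 oxygen) and the ends pair up as the C2=C3 and C9=C10 double bonds of 13. The closest known reaction types are the sensitised dearomative [2+2] photocycloadditions of benzofurans and the ring enlargement of benzofuran–alkyne photoadducts to 1-benzoxepines; the combination with an ynone that ends as a 4-pyranone is new. The pyranone is closed as a six-membered ring by the bond from the ynone α-carbon to furan C3, exo with respect to both π bonds, whereas the oxepine is not closed by a cyclisation but arises when the five-membered furan ring is enlarged by two carbons on cleavage of the central bond of the oxabicyclo[3.2.0]heptene, driven by relief of cyclobutene strain and the gain of the aromatic pyranone. The two stereocentres of 12 (C2 and C10, necessarily cis at the ring fusion) are lost on opening, so 13 has no stereocentre and nothing stereochemical is asked of this step. It needs regioselectivity, which the short rigid tether secures because only the α-carbon can reach furan C3, and chemoselectivity for the alkyne over the carbonyl (Paternò–Büchi addition or bonding through oxygen), which the linear ynone lying over the furan double bond and long-wavelength sensitisation should favour, while the ortho fluorine offers neither an abstractable hydrogen nor a nucleophilic oxygen and so shuts off δ-hydrogen abstraction and oxa-Michael closure to the wrong chromone.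

Step 7
Reactants: 13 5-fluoro-10-(2-hydroxypropan-2-yl)-7-methoxy-4′-(methoxymethoxy)oxepinochromone (C9=C10 enol ether)
Product: 14 (10R)-5-fluoro-10-(2-hydroxypropan-2-yl)-7-methoxy-4′-(methoxymethoxy)-9,10-dihydrooxepinochromone
Conditions: [Ir(cod)((S)-tBu-PHOX)]BArF (2 mol%), H2 (50 bar), CH2Cl2, rt
Reagents that add atoms: none
Why: Iridium N,P-ligand catalysed asymmetric hydrogenation of a trisubstituted cyclic enol ether, in which the chiral ligand differentiates the two faces of C9=C10 and so sets C10 under catalyst control (the (S)-ligand is shown, and the antipode that proves to deliver 10R is the one used), while the tetrasubstituted pyranone C2=C3 bond, the C–F bond and the MOM ether should stay untouched.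

Step 8
Reactants: 14 (10R)-5-fluoro-10-(2-hydroxypropan-2-yl)-7-methoxy-4′-(methoxymethoxy)-9,10-dihydrooxepinochromone
Product: 16 (10R)-5-hydroxy-10-(2-hydroxypropan-2-yl)-7-methoxy-4′-(methoxymethoxy)-9,10-dihydrooxepinochromone, via 5-(2-methylsulfonylethoxy) ether 15 (not isolated)
Conditions: MeSO2CH2CH2OH (3 equiv), NaH (4 equiv), DMF, 0 → 50 °C; aq. NH4Cl
Reagents that add atoms: 2-(methylsulfonyl)ethanol, CS(=O)(=O)CCO
Why: SNAr at C5, which lies ortho to the C4 carbonyl, by the alkoxide of 2-(methylsulfonyl)ethanol, followed by base-induced β-elimination (E1cB) of methyl vinyl sulfone from ether 15, should release the 5-phenoxide, and C10 carries no acidic hydrogen and cannot epimerise.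

Step 9
Reactants: 16 (10R)-5-hydroxy-10-(2-hydroxypropan-2-yl)-7-methoxy-4′-(methoxymethoxy)-9,10-dihydrooxepinochromone
Product: 17 (10R)-5-hydroxy-10-(2-hydroxypropan-2-yl)-6-iodo-7-methoxy-4′-(methoxymethoxy)-9,10-dihydrooxepinochromone
Conditions: BnMe3N+ ICl2− (1.05 equiv), CaCO3, CH2Cl2–MeOH, rt
Reagents that add atoms: benzyltrimethylammonium dichloroiodate, C[N+](C)(C)Cc1ccccc1.Cl[I-]Cl
Why: Electrophilic aromatic iodination by the mild dichloroiodate reagent should attack only the ring that bears the free, chelated phenol and do so ortho to that hydroxyl at C6, the pattern known for 5-hydroxy-7-alkoxyflavones, while ring B stays inert because both of its oxygens are ethers (the reason the MOM group is kept to this point).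

Step 10
Reactants: 17 (10R)-5-hydroxy-10-(2-hydroxypropan-2-yl)-6-iodo-7-methoxy-4′-(methoxymethoxy)-9,10-dihydrooxepinochromone
Product: 18 (10R)-4′,5-dihydroxy-10-(2-hydroxypropan-2-yl)-6-iodo-7-methoxy-9,10-dihydrooxepinochromone
Conditions: HCl (1.25 M in MeOH), THF, 35 °C
Reagents that add atoms: none
Why: Acid-catalysed acetal cleavage (transacetalisation with methanol), placed before the acid-sensitive electron-rich styrene exists, should leave the tertiary alcohol intact because the β-aryloxy group disfavours its ionisation, and it does not touch C10.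

Step 11
Reactants: 18 (10R)-4′,5-dihydroxy-10-(2-hydroxypropan-2-yl)-6-iodo-7-methoxy-9,10-dihydrooxepinochromone; 19 (E)-4,4,5,5-tetramethyl-2-(3-methylbut-1-en-1-yl)-1,3,2-dioxaborolane
Product: 20 (10R)-4′,5-dihydroxy-10-(2-hydroxypropan-2-yl)-7-methoxy-6-[(E)-3-methylbut-1-en-1-yl]-9,10-dihydrooxepinochromone (CNP0216454.1)
Conditions: Pd(dppf)Cl2 (5 mol%), K2CO3 (4 equiv), 1,4-dioxane–H2O (4:1), 80 °C
Reagents that add atoms: none
Why: Suzuki–Miyaura coupling, in which the alkenyl group is transferred with retention of its E geometry, should proceed readily with the aryl iodide and tolerate the free phenols as phenoxides in aqueous carbonate.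

Compound list
1 | methyl 2,4-dihydroxybenzoate | COC(=O)c1ccc(O)cc1O | starting material
2 | methyl 2-hydroxy-4-(methoxymethoxy)benzoate | COCOc1ccc(C(=O)OC)c(O)c1 | intermediate
3 | methyl bromoacetate | COC(=O)CBr | starting material
4 | methyl 2-(2-methoxy-2-oxoethoxy)-4-(methoxymethoxy)benzoate (not isolated) | COCOc1ccc(C(=O)OC)c(OCC(=O)OC)c1 | intermediate
5 | methyl 3-hydroxy-6-(methoxymethoxy)-1-benzofuran-2-carboxylate | COCOc1ccc2c(O)c(C(=O)OC)oc2c1 | intermediate
6 | 2,6-difluoro-4-methoxybenzaldehyde | COc1cc(F)c(C=O)c(F)c1 | starting material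
7 | methyl 3-(3-fluoro-2-formyl-5-methoxyphenoxy)-6-(methoxymethoxy)-1-benzofuran-2-carboxylate | COCOc1ccc2c(Oc3cc(OC)cc(F)c3C=O)c(C(=O)OC)oc2c1 | intermediate
8 | ethynylmagnesium bromide | C#C[Mg]Br | starting material
9 | bromomagnesium alkoxide of racemic methyl 3-[3-fluoro-2-(1-hydroxyprop-2-yn-1-yl)-5-methoxyphenoxy]-6-(methoxymethoxy)-1-benzofuran-2-carboxylate (not isolated) | COCOc1ccc2c(Oc3cc(OC)cc(F)c3C(O[Mg]Br)C#C)c(C(=O)OC)oc2c1 | intermediate
10 | racemic 1-(2-fluoro-6-{[2-(2-hydroxypropan-2-yl)-6-(methoxymethoxy)-1-benzofuran-3-yl]oxy}-4-methoxyphenyl)prop-2-yn-1-ol | COCOc1ccc2c(Oc3cc(OC)cc(F)c3C(O)C#C)c(C(C)(C)O)oc2c1 | intermediate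
11 | 1-(2-fluoro-6-{[2-(2-hydroxypropan-2-yl)-6-(methoxymethoxy)-1-benzofuran-3-yl]oxy}-4-methoxyphenyl)prop-2-yn-1-one (photoprecursor) | COCOc1ccc2c(Oc3cc(OC)cc(F)c3C(=O)C#C)c(C(C)(C)O)oc2c1 | intermediate
12 | racemic cis-fused cyclobutene photoadduct: former furan C2 and C3 bridged by the CH=C unit of the ynone, the chroman-4-one ring closed through O1 (not isolated) | COc1cc(F)c2C(=O)C3=CC4(C(C)(C)O)Oc5cc(OCOC)ccc5C34Oc2c1 | intermediate
13 | 5-fluoro-10-(2-hydroxypropan-2-yl)-7-methoxy-4′-(methoxymethoxy)oxepinochromone (C9=C10 enol ether) | COc1cc2oc3c(c(=O)c2c(F)c1)C=C(C(C)(C)O)Oc1cc(OCOC)ccc1-3 | intermediate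
14 | (10R)-5-fluoro-10-(2-hydroxypropan-2-yl)-7-methoxy-4′-(methoxymethoxy)-9,10-dihydrooxepinochromone | COc1cc2oc3c(c(=O)c2c(F)c1)C[C@H](C(C)(C)O)Oc1cc(OCOC)ccc1-3 | intermediate
15 | (10R)-10-(2-hydroxypropan-2-yl)-7-methoxy-4′-(methoxymethoxy)-5-[2-(methylsulfonyl)ethoxy]-9,10-dihydrooxepinochromone (not isolated) | COc1cc2oc3c(c(=O)c2c(OCCS(C)(=O)=O)c1)C[C@H](C(C)(C)O)Oc1cc(OCOC)ccc1-3 | intermediate
16 | (10R)-5-hydroxy-10-(2-hydroxypropan-2-yl)-7-methoxy-4′-(methoxymethoxy)-9,10-dihydrooxepinochromone | COc1cc2oc3c(c(=O)c2c(O)c1)C[C@H](C(C)(C)O)Oc1cc(OCOC)ccc1-3 | intermediate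
17 | (10R)-5-hydroxy-10-(2-hydroxypropan-2-yl)-6-iodo-7-methoxy-4′-(methoxymethoxy)-9,10-dihydrooxepinochromone | COc1cc2oc3c(c(=O)c2c(O)c1I)C[C@H](C(C)(C)O)Oc1cc(OCOC)ccc1-3 | intermediate
18 | (10R)-4′,5-dihydroxy-10-(2-hydroxypropan-2-yl)-6-iodo-7-methoxy-9,10-dihydrooxepinochromone | COc1cc2oc3c(c(=O)c2c(O)c1I)C[C@H](C(C)(C)O)Oc1cc(O)ccc1-3 | intermediate
19 | (E)-4,4,5,5-tetramethyl-2-(3-methylbut-1-en-1-yl)-1,3,2-dioxaborolane | CC(C)/C=C/B1OC(C)(C)C(C)(C)O1 | starting material
20 | (10R)-4′,5-dihydroxy-10-(2-hydroxypropan-2-yl)-7-methoxy-6-[(E)-3-methylbut-1-en-1-yl]-9,10-dihydrooxepinochromone (CNP0216454.1) | COc1cc2oc3c(c(=O)c2c(O)c1/C=C/C(C)C)C[C@H](C(C)(C)O)Oc1cc(O)ccc1-3 | target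

Total step count: 11. Longest linear sequence: 11 steps (1 → 20); 3, 6, 8 and 19 are purchased and enter in steps 2, 3, 4 and 11.

Steps most likely to fail

1. Step 6 (Proposed new method). The excited ynone may be consumed through its carbonyl group (oxetane formation, or bonding at oxygen followed by carbene chemistry), may decay without reacting, or the product chromophore may be photolysed further. The fallback uses only known chemistry and closes the oxepine by phenoxide opening of an epoxide on a preformed flavone. It sets out from 2 and 6 and comes back at 14, so it also passes by step 7.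
   - Benzyl bromide and K2CO3 in DMF convert 2 into methyl 2-(benzyloxy)-4-(methoxymethoxy)benzoate F1.
   - Aldehyde 6 and (4-methylpent-3-en-1-yl)magnesium bromide (THF, 0 °C) give racemic 1-(2,6-difluoro-4-methoxyphenyl)-5-methylhex-4-en-1-ol F2, which Dess–Martin periodinane oxidises to 1-(2,6-difluoro-4-methoxyphenyl)-5-methylhex-4-en-1-one F3.
   - The lithium enolate of F3 (LiHMDS, THF, −78 °C → rt) is acylated by F1 in a crossed Claisen condensation to 1-[2-(benzyloxy)-4-(methoxymethoxy)phenyl]-3-(2,6-difluoro-4-methoxyphenyl)-2-(3-methylbut-2-en-1-yl)propane-1,3-dione F4.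
   - K2CO3 in DMF at 80 °C closes the pyranone by intramolecular SNAr of the enolate oxygen on an ortho C–F bond, giving 2-[2-(benzyloxy)-4-(methoxymethoxy)phenyl]-5-fluoro-7-methoxy-3-(3-methylbut-2-en-1-yl)-4H-chromen-4-one F5.
   - Shi epoxidation (Oxone, K2CO3 buffer, MeCN–dimethoxymethane, 0 °C, with the enantiomer of the fructose-derived ketone that delivers the 2S epoxide) gives 2-[2-(benzyloxy)-4-(methoxymethoxy)phenyl]-3-{[(2S)-3,3-dimethyloxiran-2-yl]methyl}-5-fluoro-7-methoxy-4H-chromen-4-one F6.
   - Hydrogenolysis (H2, Pd/C, EtOAc) frees the phenol to give 3-{[(2S)-3,3-dimethyloxiran-2-yl]methyl}-5-fluoro-2-[2-hydroxy-4-(methoxymethoxy)phenyl]-7-methoxy-4H-chromen-4-one F7.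
   - K2CO3 in DMF lets the phenoxide open the epoxide at its secondary carbon (7-exo-tet, inversion), which should give 14 with the 10R configuration.

2. Step 7. Facial discrimination may be poor at a hindered enol ether flanked by a tertiary carbinol, and the acidic cationic iridium hydride may ionise that allylic carbinol. The fallback replaces asymmetric catalysis by resolution; it sets out from 13 and comes back at 14. Non-selective hydrogenation (H2 1 bar, Rh/Al2O3, EtOAc, trace Et3N) gives racemic 5-fluoro-10-(2-hydroxypropan-2-yl)-7-methoxy-4′-(methoxymethoxy)-9,10-dihydrooxepinochromone F8. The enantiomers are separated by preparative chromatography on a chiral stationary phase (supercritical CO2–MeOH, amylose carbamate phase); the (10R)-enantiomer is 14 and the (10S)-enantiomer F9 is set aside. The configuration would be assigned by comparison with 14 from the epoxide route under point 1.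

3. Step 8. Addition at C5 may be slow because two ring oxygens feed electron density into the positions that must accept the negative charge, and the oxygen nucleophile may instead add at C2 of the pyranone and open it. The fallback makes the C5–O bond earlier, where the fluorine is ortho to a formyl group; it sets out from 7 and comes back at 16. Its cost is that the alkoxy group brings O–CH2 hydrogens near the excited ynone in the photochemical step.
   - 2-(Trimethylsilyl)ethanol and NaH (THF, 0 °C) displace the fluoride of 7 to give methyl 3-{2-formyl-5-methoxy-3-[2-(trimethylsilyl)ethoxy]phenoxy}-6-(methoxymethoxy)-1-benzofuran-2-carboxylate F10.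
   - The conditions of step 4 give, by way of the bromomagnesium alkoxide of the propargylic alcohol ester F11 (not isolated), the racemic diol 1-(2-{[2-(2-hydroxypropan-2-yl)-6-(methoxymethoxy)-1-benzofuran-3-yl]oxy}-4-methoxy-6-[2-(trimethylsilyl)ethoxy]phenyl)prop-2-yn-1-ol F12.
   - The conditions of step 5 give the corresponding prop-2-yn-1-one F13.
   - The conditions of step 6 give, through the cis-fused cyclobutene photoadduct F14 (not isolated), 10-(2-hydroxypropan-2-yl)-7-methoxy-4′-(methoxymethoxy)-5-[2-(trimethylsilyl)ethoxy]oxepinochromone F15.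
   - The conditions of step 7 give its (10R)-9,10-dihydro derivative F16.
   - TBAF (THF, 50 °C) fragments the silylethyl ether and releases the phenol, giving 16.

Further compounds
F1 | step 6 | methyl 2-(benzyloxy)-4-(methoxymethoxy)benzoate | COCOc1ccc(C(=O)OC)c(OCc2ccccc2)c1
F2 | step 6 | racemic 1-(2,6-difluoro-4-methoxyphenyl)-5-methylhex-4-en-1-ol | COc1cc(F)c(C(O)CCC=C(C)C)c(F)c1
F3 | step 6 | 1-(2,6-difluoro-4-methoxyphenyl)-5-methylhex-4-en-1-one | COc1cc(F)c(C(=O)CCC=C(C)C)c(F)c1
F4 | step 6 | 1-[2-(benzyloxy)-4-(methoxymethoxy)phenyl]-3-(2,6-difluoro-4-methoxyphenyl)-2-(3-methylbut-2-en-1-yl)propane-1,3-dione | COCOc1ccc(C(=O)C(CC=C(C)C)C(=O)c2c(F)cc(OC)cc2F)c(OCc2ccccc2)c1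
F5 | step 6 | 2-[2-(benzyloxy)-4-(methoxymethoxy)phenyl]-5-fluoro-7-methoxy-3-(3-methylbut-2-en-1-yl)-4H-chromen-4-one | COc1cc2oc(-c3ccc(OCOC)cc3OCc3ccccc3)c(CC=C(C)C)c(=O)c2c(F)c1
F6 | step 6 | 2-[2-(benzyloxy)-4-(methoxymethoxy)phenyl]-3-{[(2S)-3,3-dimethyloxiran-2-yl]methyl}-5-fluoro-7-methoxy-4H-chromen-4-one | COc1cc2oc(-c3ccc(OCOC)cc3OCc3ccccc3)c(C[C@@H]3OC3(C)C)c(=O)c2c(F)c1
F7 | step 6 | 3-{[(2S)-3,3-dimethyloxiran-2-yl]methyl}-5-fluoro-2-[2-hydroxy-4-(methoxymethoxy)phenyl]-7-methoxy-4H-chromen-4-one | COc1cc2oc(-c3ccc(OCOC)cc3O)c(C[C@@H]3OC3(C)C)c(=O)c2c(F)c1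
F8 | step 7 | racemic 5-fluoro-10-(2-hydroxypropan-2-yl)-7-methoxy-4′-(methoxymethoxy)-9,10-dihydrooxepinochromone | COc1cc2oc3c(c(=O)c2c(F)c1)CC(C(C)(C)O)Oc1cc(OCOC)ccc1-3
F9 | step 7 | (10S)-5-fluoro-10-(2-hydroxypropan-2-yl)-7-methoxy-4′-(methoxymethoxy)-9,10-dihydrooxepinochromone | COc1cc2oc3c(c(=O)c2c(F)c1)C[C@@H](C(C)(C)O)Oc1cc(OCOC)ccc1-3
F10 | step 8 | methyl 3-{2-formyl-5-methoxy-3-[2-(trimethylsilyl)ethoxy]phenoxy}-6-(methoxymethoxy)-1-benzofuran-2-carboxylate | COCOc1ccc2c(Oc3cc(OC)cc(OCC[Si](C)(C)C)c3C=O)c(C(=O)OC)oc2c1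
F11 | step 8 | bromomagnesium alkoxide of the racemic propargylic alcohol ester in the 2-(trimethylsilyl)ethoxy series (not isolated) | COCOc1ccc2c(Oc3cc(OC)cc(OCC[Si](C)(C)C)c3C(O[Mg]Br)C#C)c(C(=O)OC)oc2c1
F12 | step 8 | racemic 1-(2-{[2-(2-hydroxypropan-2-yl)-6-(methoxymethoxy)-1-benzofuran-3-yl]oxy}-4-methoxy-6-[2-(trimethylsilyl)ethoxy]phenyl)prop-2-yn-1-ol | COCOc1ccc2c(Oc3cc(OC)cc(OCC[Si](C)(C)C)c3C(O)C#C)c(C(C)(C)O)oc2c1
F13 | step 8 | 1-(2-{[2-(2-hydroxypropan-2-yl)-6-(methoxymethoxy)-1-benzofuran-3-yl]oxy}-4-methoxy-6-[2-(trimethylsilyl)ethoxy]phenyl)prop-2-yn-1-one | COCOc1ccc2c(Oc3cc(OC)cc(OCC[Si](C)(C)C)c3C(=O)C#C)c(C(C)(C)O)oc2c1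
F14 | step 8 | racemic cis-fused cyclobutene photoadduct in the 2-(trimethylsilyl)ethoxy series (not isolated) | COc1cc(OCC[Si](C)(C)C)c2C(=O)C3=CC4(C(C)(C)O)Oc5cc(OCOC)ccc5C34Oc2c1
F15 | step 8 | 10-(2-hydroxypropan-2-yl)-7-methoxy-4′-(methoxymethoxy)-5-[2-(trimethylsilyl)ethoxy]oxepinochromone (C9=C10 enol ether) | COc1cc2oc3c(c(=O)c2c(OCC[Si](C)(C)C)c1)C=C(C(C)(C)O)Oc1cc(OCOC)ccc1-3
F16 | step 8 | (10R)-10-(2-hydroxypropan-2-yl)-7-methoxy-4′-(methoxymethoxy)-5-[2-(trimethylsilyl)ethoxy]-9,10-dihydrooxepinochromone | COc1cc2oc3c(c(=O)c2c(OCC[Si](C)(C)C)c1)C[C@H](C(C)(C)O)Oc1cc(OCOC)ccc1-3
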